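The route rests on cutting the C3=C4 bond of the 2H-pyran ring. This cis alkene lies between arene carbon C4a and the fully substituted C2, so it can be formed last by ring-closing metathesis, after the C2–O1 tertiary aryl ether has been set with its configuration. In one operation the metathesis closes the pyran ring and installs the chromene alkene while no stereocentre is formed or disturbed. The precursor 22 is a 2-vinylaryl ether: a trimethoxystyrene whose phenolic oxygen carries the (S)-configured carbon bearing methyl, vinyl and the ethylene tether to the (1R,3R)-dimethyl-methylidenecyclohexane, which is built from (R)-citronellal by a gold-catalysed enol ether–alkyne closure.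

Key step: step 15

Remark 1: the (R,R) ligand in step 13 is assumed to give the (S) ether from the E carbonate; the sense is calibrated on geranyl methyl carbonate beforehand and the mirror-image ligand is used if it proves opposite.
Remark 2: aldehyde 9 reads 1S only because formyl outranks the methylidene carbon; its ring has the spatial arrangement of the (1R,3R) unit of the target.

Step 1
Reactants: 1 (3R)-3,7-dimethyloct-6-enal, (R)-citronellal
Product: 3 (3R)-3,7-dimethyloct-6-en-1-yne, via alkenyl nonaflate 2 (not isolated)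
Conditions: n-C4F9SO2F (1.2 equiv), t-BuN=P(NC4H8)3 (BTPP, 2.5 equiv), DMF, −20 °C → rt
Reagents that add atoms: none
Why: One-pot alkyne synthesis from an enolisable aldehyde (enolate O-nonaflation, then base-induced elimination of the alkenyl nonaflate), in which the basic medium avoids the acid-triggered ene cyclisation of citronellal and the C3 stereocentre, now propargylic, is not deprotonated.

Step 2
Reactants: 3 (3R)-3,7-dimethyloct-6-en-1-yne
Product: 6 (2E,6R)-2,6-dimethyloct-2-en-7-ynal, via ozonide 4 (not isolated), via alkynal 5 (not isolated)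
Conditions: O3, CH2Cl2, −78 °C; PPh3, −78 °C → rt; then Ph3P=C(CH3)CHO, toluene, 80 °C
Reagents that add atoms: 2-(triphenylphosphoranylidene)propanal, CC(C=O)=P(c1ccccc1)(c1ccccc1)c1ccccc1
Why: Ozonolysis followed by Wittig olefination in one pot, in which ozone should cleave the electron-rich trisubstituted alkene far faster than the terminal alkyne and the stabilised formyl ylide should give the E enal.

Step 3
Reactants: 6 (2E,6R)-2,6-dimethyloct-2-en-7-ynal
Product: 7 (6R)-2,6-dimethyloct-7-ynal (both C2 epimers)
Conditions: diethyl 2,6-dimethyl-1,4-dihydropyridine-3,5-dicarboxylate (1.1 equiv), (PhCH2)2NH2+ CF3CO2− (10 mol%), THF, rt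
Reagents that add atoms: none
Why: Organocatalytic conjugate transfer hydrogenation, in which the iminium ion of the enal takes hydride from the Hantzsch ester at C3 while alkyne and formyl group stay untouched; the C2 centre formed here becomes sp2 again in step 4, so its configuration does not matter.

Step 4
Reactants: 7 (6R)-2,6-dimethyloct-7-ynal
Product: 8 {[(6R)-2,6-dimethyloct-1-en-7-yn-1-yl]oxy}tri(propan-2-yl)silane (E/Z mixture)
Conditions: i-Pr3SiOTf (1.2 equiv), Et3N, CH2Cl2, 0 °C → rt
Reagents that add atoms: triisopropylsilyl trifluoromethanesulfonate, CC(C)[Si](OS(=O)(=O)C(F)(F)F)(C(C)C)C(C)C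
Why: Soft enolisation and O-silylation of an α-branched aldehyde gives the silyl enol ether, and both geometric isomers converge in step 5.

Step 5
Reactants: 8 {[(6R)-2,6-dimethyloct-1-en-7-yn-1-yl]oxy}tri(propan-2-yl)silane
Product: 9 (1S,3R)-1,3-dimethyl-2-methylidenecyclohexane-1-carbaldehyde
Conditions: Ph3PAuCl (5 mol%), AgBF4 (5 mol%), CH2Cl2/MeOH (10:1), rt
Reagents that add atoms: none
Why: Gold-catalysed Conia-ene-type 6-exo-dig carbocyclisation of a silyl enol ether onto a terminal alkyne, in which anti attack places gold on the exocyclic carbon syn to C3, so allylic 1,3-strain should turn the C3 methyl axial in the chair-like transition state and the flat O-silylated formyl carbon (not the methyl) should take the syn-axial site at the new quaternary C1, giving formyl cis to the C3 methyl, while methanol removes the silyl group and protonates the vinyl–gold bond.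

Step 6
Reactants: 9 (1S,3R)-1,3-dimethyl-2-methylidenecyclohexane-1-carbaldehyde
Product: 10 (3E)-4-[(1R,3R)-1,3-dimethyl-2-methylidenecyclohexyl]but-3-en-2-one
Conditions: (EtO)2P(O)CH2C(O)CH3, NaH, THF, 0 °C → 60 °C
Reagents that add atoms: diethyl (2-oxopropyl)phosphonate, CCOP(=O)(CC(C)=O)OCC
Why: Horner–Wadsworth–Emmons olefination of a non-enolisable neopentyl-type aldehyde with a stabilised phosphonate anion should give the E enone.

Step 7
Reactants: 10 (3E)-4-[(1R,3R)-1,3-dimethyl-2-methylidenecyclohexyl]but-3-en-2-one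
Product: 11 4-[(1R,3R)-1,3-dimethyl-2-methylidenecyclohexyl]butan-2-one
Conditions: [(Ph3P)CuH]6 (0.4 equiv), H2O (2 equiv), THF, rt
Reagents that add atoms: none
Why: Conjugate reduction by the phosphine-stabilised copper hydride hexamer delivers hydride only to the enone β-carbon and leaves the unactivated exocyclic alkene alone.

Step 8
Reactants: 11 4-[(1R,3R)-1,3-dimethyl-2-methylidenecyclohexyl]butan-2-one
Product: 13 (1R,3R)-1-(but-3-yn-1-yl)-1,3-dimethyl-2-methylidenecyclohexane, via enol phosphate 12 (not isolated)
Conditions: LiN(i-Pr)2 (1.05 equiv), THF, −78 °C; ClP(O)(OEt)2; LiN(i-Pr)2 (2.3 equiv), −78 °C → rt; aq NH4Cl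
Reagents that add atoms: none
Why: Negishi alkyne synthesis from a methyl ketone (kinetic deprotonation at the methyl group, O-phosphorylation, then elimination of the enol phosphate), whose minor internal-enolate products stay non-polar and are removed after step 9.

Step 9
Reactants: 13 (1R,3R)-1-(but-3-yn-1-yl)-1,3-dimethyl-2-methylidenecyclohexane
Product: 15 (2E)-5-[(1R,3R)-1,3-dimethyl-2-methylidenecyclohexyl]-3-methylpent-2-en-1-ol, via alkenylalane 14 (not isolated)
Conditions: AlMe3 (2.5 equiv), Cp2ZrCl2 (0.25 equiv), CH2Cl2, 0 °C → rt; (CH2O)n, THF, 0 °C → rt; aq NH4Cl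
Reagents that add atoms: trimethylaluminium, C[Al](C)C; formaldehyde (as paraformaldehyde), C=O
Why: Zirconium-catalysed Negishi carboalumination adds methyl and aluminium syn across the terminal alkyne and trapping with formaldehyde keeps the geometry, so only the E allylic alcohol should form, while the hindered 1,1-disubstituted alkene does not react.

Step 10
Reactants: 15 (2E)-5-[(1R,3R)-1,3-dimethyl-2-methylidenecyclohexyl]-3-methylpent-2-en-1-ol
Product: 16 (2E)-5-[(1R,3R)-1,3-dimethyl-2-methylidenecyclohexyl]-3-methylpent-2-en-1-yl methyl carbonate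
Conditions: ClCO2Me, pyridine, CH2Cl2, 0 °C
Reagents that add atoms: methyl chloroformate, COC(=O)Cl
Why: Acylation of the primary allylic alcohol gives the carbonate leaving group needed for ionisation in step 13.

Step 11
Reactants: 17 2,4,5-trimethoxybenzaldehyde
Product: 19 2,4,5-trimethoxyphenol, via aryl formate 18 (not isolated)
Conditions: m-CPBA, CH2Cl2, 0 °C → rt; then KOH, MeOH/H2O, 0 °C; HCl work-up
Reagents that add atoms: 3-chloroperbenzoic acid, OOC(=O)c1cccc(Cl)c1
Why: Baeyer–Villiger (Dakin-type) oxidation, in which the electron-rich aryl group migrates to oxygen and the formate is then saponified.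

Step 12
Reactants: 19 2,4,5-trimethoxyphenol
Product: 20 2-hydroxy-3,5,6-trimethoxybenzaldehyde
Conditions: MgCl2, Et3N, (CH2O)n, MeCN, 80 °C
Reagents that add atoms: formaldehyde (as paraformaldehyde), C=O
Why: Magnesium-mediated ortho-formylation of a phenol (Casnati–Skattebøl) is ortho-specific through the magnesium phenoxide–formaldehyde chelate, and the ring has only one free ortho position.

Step 13
Reactants: 16 (2E)-5-[(1R,3R)-1,3-dimethyl-2-methylidenecyclohexyl]-3-methylpent-2-en-1-yl methyl carbonate; 20 2-hydroxy-3,5,6-trimethoxybenzaldehyde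
Product: 21 2-{[(3S)-5-[(1R,3R)-1,3-dimethyl-2-methylidenecyclohexyl]-3-methylpent-1-en-3-yl]oxy}-3,5,6-trimethoxybenzaldehyde
Conditions: Pd2(dba)3·CHCl3 (2 mol%), (R,R)-DACH-phenyl Trost ligand (6 mol%), CH2Cl2, rt
Reagents that add atoms: none
Why: Palladium-catalysed asymmetric allylic etherification of a phenol (Tsuji–Trost type), in which zerovalent palladium ionises the carbonate, the π-allyl complex equilibrates its faces through the primary σ-allyl form, the phenoxide of 20 attacks the more substituted terminus inside the chiral pocket, and the ligand alone (the ring stereocentres are remote) sets the (S) configuration of the tertiary ether carbon.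

Step 14
Reactants: 21 2-{[(3S)-5-[(1R,3R)-1,3-dimethyl-2-methylidenecyclohexyl]-3-methylpent-1-en-3-yl]oxy}-3,5,6-trimethoxybenzaldehyde
Product: 22 1-{[(3S)-5-[(1R,3R)-1,3-dimethyl-2-methylidenecyclohexyl]-3-methylpent-1-en-3-yl]oxy}-2-ethenyl-3,4,6-trimethoxybenzene
Conditions: Ph3PCH3Br, KOt-Bu, THF, 0 °C → rt
Reagents that add atoms: methyltriphenylphosphonium bromide, C[P+](c1ccccc1)(c1ccccc1)c1ccccc1.[Br-]
Why: Wittig methylenation with the small, reactive methylidene ylide converts the hindered aryl aldehyde into the styrene under basic conditions that leave the tertiary allyl aryl ether intact.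

Step 15
Reactants: 22 1-{[(3S)-5-[(1R,3R)-1,3-dimethyl-2-methylidenecyclohexyl]-3-methylpent-1-en-3-yl]oxy}-2-ethenyl-3,4,6-trimethoxybenzene
Product: 23 (2S)-2-{2-[(1R,3R)-1,3-dimethyl-2-methylidenecyclohexyl]ethyl}-5,6,8-trimethoxy-2-methyl-2H-chromene
Conditions: second-generation Grubbs catalyst RuCl2(=CHPh)(PCy3)(H2IMes) (5 mol%), CH2Cl2 (0.005 M), 40 °C
Reagents that add atoms: none
Why: The ruthenium benzylidene first exchanges with the unhindered styrene vinyl on C4a, the new alkylidene adds across the vinyl group on C2 to give a ruthenacyclobutane, and cycloreversion releases the chromene and a ruthenium methylidene that carries the cycle, with ethene lost. The closest known reaction type is ring-closing metathesis of 2-vinylaryl allyl ethers to 2H-chromenes, 2,2-disubstituted ones included. The six-membered pyran ring is closed by joining the two inner alkene carbons as C3=C4, and the ring size allows only the cis alkene. No stereocentre is created, and the neutral conditions never open the C2–O1 bond, so the configuration set in step 13 is carried through. The step needs chemoselectivity among three alkenes, which the substrate secures because the exocyclic methylidene is 1,1-disubstituted and flanked by the quaternary C1 and the tertiary C3 of the carbocycle, too hindered to enter the cycle.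

Step 16
Reactants: 23 (2S)-2-{2-[(1R,3R)-1,3-dimethyl-2-methylidenecyclohexyl]ethyl}-5,6,8-trimethoxy-2-methyl-2H-chromene
Product: 24 metachromin E, (2S)-2-{2-[(1R,3R)-1,3-dimethyl-2-methylidenecyclohexyl]ethyl}-6-methoxy-2-methyl-2H-chromene-5,8-dione
Conditions: (NH4)2Ce(NO3)6 (2.5 equiv), MeCN/H2O (2:1), 0 °C
Reagents that add atoms: water, O
Why: Oxidative demethylation with ceric ammonium nitrate, in which the arene radical cation is attacked by water at the para-related C5 and C8 methoxy carbons to give the 5,8-quinone, the C6 methoxy group surviving as a vinylogous ester.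

Compound list
1 | (3R)-3,7-dimethyloct-6-enal, (R)-citronellal | O=CC[C@H](C)CCC=C(C)C | starting material
2 | (3R)-3,7-dimethylocta-1,6-dien-1-yl nonafluorobutane-1-sulfonate (E/Z mixture) | CC(C)=CCC[C@@H](C)C=COS(=O)(=O)C(F)(F)C(F)(F)C(F)(F)C(F)(F)F | intermediate
3 | (3R)-3,7-dimethyloct-6-en-1-yne | C#C[C@H](C)CCC=C(C)C | intermediate
4 | 3,3-dimethyl-5-[(3R)-3-methylpent-4-yn-1-yl]-1,2,4-trioxolane (both epimers at C5) | C#C[C@H](C)CCC1OOC(C)(C)O1 | intermediate
5 | (4R)-4-methylhex-5-ynal | C#C[C@H](C)CCC=O | intermediate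
6 | (2E,6R)-2,6-dimethyloct-2-en-7-ynal | C#C[C@H](C)CC/C=C(\C)C=O | intermediate
7 | (6R)-2,6-dimethyloct-7-ynal (both C2 epimers) | C#C[C@H](C)CCCC(C)C=O | intermediate
8 | {[(6R)-2,6-dimethyloct-1-en-7-yn-1-yl]oxy}tri(propan-2-yl)silane (E/Z mixture) | C#C[C@H](C)CCCC(C)=CO[Si](C(C)C)(C(C)C)C(C)C | intermediate
9 | (1S,3R)-1,3-dimethyl-2-methylidenecyclohexane-1-carbaldehyde | C=C1[C@H](C)CCC[C@]1(C)C=O | intermediate
10 | (3E)-4-[(1R,3R)-1,3-dimethyl-2-methylidenecyclohexyl]but-3-en-2-one | C=C1[C@H](C)CCC[C@]1(C)/C=C/C(C)=O | intermediate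
11 | 4-[(1R,3R)-1,3-dimethyl-2-methylidenecyclohexyl]butan-2-one | C=C1[C@H](C)CCC[C@]1(C)CCC(C)=O | intermediate
12 | 4-[(1R,3R)-1,3-dimethyl-2-methylidenecyclohexyl]but-1-en-2-yl diethyl phosphate | C=C1[C@H](C)CCC[C@]1(C)CCC(=C)OP(=O)(OCC)OCC | intermediate
13 | (1R,3R)-1-(but-3-yn-1-yl)-1,3-dimethyl-2-methylidenecyclohexane | C=C1[C@H](C)CCC[C@]1(C)CCC#C | intermediate
14 | [(1E)-4-[(1R,3R)-1,3-dimethyl-2-methylidenecyclohexyl]-2-methylbut-1-en-1-yl]dimethylalumane | C=C1[C@H](C)CCC[C@]1(C)CC/C(C)=C/[Al](C)C | intermediate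
15 | (2E)-5-[(1R,3R)-1,3-dimethyl-2-methylidenecyclohexyl]-3-methylpent-2-en-1-ol | C=C1[C@H](C)CCC[C@]1(C)CC/C(C)=C/CO | intermediate
16 | (2E)-5-[(1R,3R)-1,3-dimethyl-2-methylidenecyclohexyl]-3-methylpent-2-en-1-yl methyl carbonate | C=C1[C@H](C)CCC[C@]1(C)CC/C(C)=C/COC(=O)OC | intermediate
17 | 2,4,5-trimethoxybenzaldehyde | COc1cc(OC)c(C=O)cc1OC | starting material
18 | 2,4,5-trimethoxyphenyl formate | COc1cc(OC)c(OC=O)cc1OC | intermediate
19 | 2,4,5-trimethoxyphenol | COc1cc(OC)c(O)cc1OC | intermediate
20 | 2-hydroxy-3,5,6-trimethoxybenzaldehyde | COc1cc(OC)c(OC)c(C=O)c1O | intermediate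
21 | 2-{[(3S)-5-[(1R,3R)-1,3-dimethyl-2-methylidenecyclohexyl]-3-methylpent-1-en-3-yl]oxy}-3,5,6-trimethoxybenzaldehyde | C=C1[C@H](C)CCC[C@]1(C)CC[C@@](C)(C=C)Oc1c(C=O)c(OC)c(OC)cc1OC | intermediate
22 | 1-{[(3S)-5-[(1R,3R)-1,3-dimethyl-2-methylidenecyclohexyl]-3-methylpent-1-en-3-yl]oxy}-2-ethenyl-3,4,6-trimethoxybenzene | C=C1[C@H](C)CCC[C@]1(C)CC[C@@](C)(C=C)Oc1c(C=C)c(OC)c(OC)cc1OC | intermediate
23 | (2S)-2-{2-[(1R,3R)-1,3-dimethyl-2-methylidenecyclohexyl]ethyl}-5,6,8-trimethoxy-2-methyl-2H-chromene | C=C1[C@H](C)CCC[C@]1(C)CC[C@@]1(C)C=Cc2c(O1)c(OC)cc(OC)c2OC | intermediate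
24 | metachromin E, (2S)-2-{2-[(1R,3R)-1,3-dimethyl-2-methylidenecyclohexyl]ethyl}-6-methoxy-2-methyl-2H-chromene-5,8-dione | C=C1[C@H](C)CCC[C@]1(C)CC[C@@]1(C)C=CC2=C(O1)C(=O)C=C(OC)C2=O | target

Total step count: 16
Longest linear sequence: 14 steps (steps 1 to 10, then 13 to 16)

Steps most likely to fail

Step 5. What may go wrong is poor discrimination between the two faces of the enol ether carbon, so that the C1 epimer forms beside 9, or slow six-membered closure with competing solvolysis of the alkyne. The fallback replaces substrate control by catalyst control and sets out from aldehyde 7, leaving out 8. Aldehyde 7 is condensed in the flask with cyclohexylamine and the enamine is cyclised onto the alkyne with Cu(OTf)2 and an atropisomeric bisphosphine such as DTBM-MeO-BIPHEP (cooperative amine/copper carbocyclisation of α-branched formyl alkynes). The ligand antipode is chosen so that it reinforces formation of 9, where the route is rejoined; no new isolable compound is made (F0).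

Step 13. What may go wrong is attack of the hindered, hydrogen-bonded phenoxide at the unsubstituted allyl terminus, erosion of enantioface control, or re-ionisation of the tertiary ether once formed. The fallback forms the C–O bond by epoxide opening and sets out from alcohol 15. Sharpless asymmetric epoxidation (Ti(Oi-Pr)4, D-(−)-diethyl tartrate, t-BuOOH) gives [(2R,3R)-3-{2-[(1R,3R)-1,3-dimethyl-2-methylidenecyclohexyl]ethyl}-3-methyloxiran-2-yl]methanol F1. Opening of F1 by phenol 20 at the tertiary C3 with inversion, mediated by Ti(Oi-Pr)4, gives 2-{[(2R,3S)-5-[(1R,3R)-1,3-dimethyl-2-methylidenecyclohexyl]-1,2-dihydroxy-3-methylpentan-3-yl]oxy}-3,5,6-trimethoxybenzaldehyde F2. Deoxygenation of the 1,2-diol to the alkene (PPh3, I2, imidazole, toluene, heat) then gives 21, where the route is rejoined.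

Step 1. What may go wrong is self-condensation of the aldehyde enolate before O-sulfonylation, or base-induced migration of the new triple bond with loss of the propargylic stereocentre. The fallback removes one carbon and adds one back, and sets out from 1. Condensation with pyrrolidine gives 1-[(1E,3R)-3,7-dimethylocta-1,6-dien-1-yl]pyrrolidine F3. Oxidative cleavage of the enamine double bond (O2, CuCl, MeCN) gives (2R)-2,6-dimethylhept-5-enal F4. Dibromo-olefination (CBr4, PPh3, CH2Cl2, 0 °C) gives (3R)-1,1-dibromo-3,7-dimethylocta-1,6-diene F5, and n-BuLi (THF, −78 °C; Corey–Fuchs) then gives alkyne 3, where the route is rejoined.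

Further compounds
F0 | step 5 | none | none
F1 | step 13 | [(2R,3R)-3-{2-[(1R,3R)-1,3-dimethyl-2-methylidenecyclohexyl]ethyl}-3-methyloxiran-2-yl]methanol | C=C1[C@H](C)CCC[C@]1(C)CC[C@@]2(C)O[C@@H]2CO
F2 | step 13 | 2-{[(2R,3S)-5-[(1R,3R)-1,3-dimethyl-2-methylidenecyclohexyl]-1,2-dihydroxy-3-methylpentan-3-yl]oxy}-3,5,6-trimethoxybenzaldehyde | C=C1[C@H](C)CCC[C@]1(C)CC[C@@](C)([C@H](O)CO)Oc1c(C=O)c(OC)c(OC)cc1OC
F3 | step 1 | 1-[(1E,3R)-3,7-dimethylocta-1,6-dien-1-yl]pyrrolidine | CC(C)=CCC[C@@H](C)/C=C/N1CCCC1
F4 | step 1 | (2R)-2,6-dimethylhept-5-enal | O=C[C@H](C)CCC=C(C)C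
F5 | step 1 | (3R)-1,1-dibromo-3,7-dimethylocta-1,6-diene | BrC(Br)=C[C@H](C)CCC=C(C)C
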